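## Retrosynthetic overview
1. The target comes from the (S)-1,3-diol carrying a TES group on its tertiary OH, by palmitoylation of the primary OH and then fluoride desilylation.
2. The primary alcohol comes from hydride removal of an Oppolzer sultam from an α-(indol-3-yl)acyl sultam.
3. Key step: the indole C3–Cα bond is made by direct Cu(II)-mediated oxidative coupling of unprotected 5-prenylindole with the chiral sultam enolate. This formal C–H/C–H union sets the only stereocentre and replaces the usual alkylation or aldol of an indole-3-acetate, or an epoxide opening.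
4. The acyl sultam comes from acetyl sultam and acetone (aldol with in-flask silylation). 5-Prenylindole comes from 5-bromoindole and a prenylstannane (Stille).
5. No ring is built. The indole bicycle is bought intact, and the sultam rings serve only as the auxiliary and are recovered.

Assumption: the acyl chain is unbranched hexadecanoyl, and the (2R)-sultam (Z)-enolate reacts on its Cα-Re face in the oxidative coupling as it does in its alkylations, which can be checked by X-ray on the crystalline coupling product.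

## Route

Step 1
Reactants: 1 5-bromo-1H-indole; 2 tributyl(3-methylbut-2-en-1-yl)stannane
Product: 3 5-(3-methylbut-2-en-1-yl)-1H-indole
Conditions: Pd(PPh3)4 (5 mol %), DMF, 100 °C
Reagents that add atoms: tributyl(3-methylbut-2-en-1-yl)stannane (2), CCCC[Sn](CCCC)(CCCC)CC=C(C)C
Why: Migita–Kosugi–Stille cross-coupling, in which Pd(0) inserts into C5–Br, transmetalation gives an aryl(η3-prenyl)palladium species, reductive elimination at the unsubstituted allyl terminus gives the linear prenyl arene, and the neutral medium tolerates the free N–H.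

Step 2
Reactants: 4 (2R)-bornane-10,2-sultam; 5 acetyl chloride
Product: 7 (2R)-N-acetylbornane-10,2-sultam, via sodium sultamide 6 (not isolated)
Conditions: NaH, toluene, 0 °C to rt; then AcCl
Reagents that add atoms: acetyl chloride (5), CC(=O)Cl
Why: N-acylation of the acidic sultam N–H through its sodium salt is the standard loading of the Oppolzer auxiliary and leaves its three stereocentres untouched.

Step 3
Reactants: 7 (2R)-N-acetylbornane-10,2-sultam; 8 acetone; 9 triethylsilyl trifluoromethanesulfonate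
Product: 12 (2R)-N-[3-methyl-3-(triethylsilyloxy)butanoyl]bornane-10,2-sultam, via lithium enolate 10 (not isolated), via lithium aldolate 11 (not isolated)
Conditions: LiHMDS (1.05 equiv), THF, −78 °C; acetone (1.5 equiv), −78 °C; TESOTf (1.6 equiv), −78 to −40 °C
Reagents that add atoms: acetone (8), CC(C)=O; triethylsilyl trifluoromethanesulfonate (9), CC[Si](CC)(CC)OS(=O)(=O)C(F)(F)F
Why: Lithium acetate-type aldol addition to a symmetrical ketone creates no stereocentre, and the tertiary aldolate is O-silylated by the triflate at low temperature before retro-aldol or β-lactonisation can compete.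

Step 4
Reactants: 12 (2R)-N-[3-methyl-3-(triethylsilyloxy)butanoyl]bornane-10,2-sultam; 3 5-(3-methylbut-2-en-1-yl)-1H-indole
Product: 15 (2R)-N-{(2R)-3-methyl-2-[5-(3-methylbut-2-en-1-yl)-1H-indol-3-yl]-3-(triethylsilyloxy)butanoyl}bornane-10,2-sultam, via lithium (Z)-enolate 13 (not isolated), via lithium 5-prenylindolide 14 (not isolated)
Conditions: 3 (2 equiv, excess recovered), LiHMDS (3.3 equiv), THF, −78 °C; copper(II) 2-ethylhexanoate (2 equiv), −78 to −20 °C; aq NH4Cl/NH4OH
Reagents that add atoms: none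
Why: In this Baran-type Cu(II)-mediated oxidative enolate–indole heterocoupling both anions bind copper, one-electron oxidation joins Cα to indole C3 and tautomerisation restores the indole, while the chelated (Z)-enolate of the (2R)-sultam is open only on its Cα-Re face, which sets (R) at Cα (the future S centre), and the Li-chelated in-plane β-C–O bond lies orthogonal to the enolate π system so that β-elimination stays slow in the cold.

Step 5
Reactants: 15 (2R)-N-{(2R)-3-methyl-2-[5-(3-methylbut-2-en-1-yl)-1H-indol-3-yl]-3-(triethylsilyloxy)butanoyl}bornane-10,2-sultam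
Product: 17 (2S)-3-methyl-2-[5-(3-methylbut-2-en-1-yl)-1H-indol-3-yl]-3-(triethylsilyloxy)butan-1-ol, via aldehyde 16 (not isolated)
Conditions: LiAlH4 (3 equiv), THF, −20 to 0 °C; Na2SO4·10H2O quench
Reagents that add atoms: none
Why: Reductive cleavage of an N-acylsultam with LiAlH4 (standard auxiliary removal) proceeds through the aldehyde without touching the stereocentre (the descriptor changes from R to S only because CH2OH ranks below CMe2OSi), and the alkene, indole and silyl ether are inert to hydride.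

Step 6
Reactants: 17 (2S)-3-methyl-2-[5-(3-methylbut-2-en-1-yl)-1H-indol-3-yl]-3-(triethylsilyloxy)butan-1-ol; 18 hexadecanoyl chloride
Product: 19 (2S)-3-methyl-2-[5-(3-methylbut-2-en-1-yl)-1H-indol-3-yl]-3-(triethylsilyloxy)butyl hexadecanoate
Conditions: 18 (1.1 equiv), pyridine, CH2Cl2, 0 °C
Reagents that add atoms: hexadecanoyl chloride (18), CCCCCCCCCCCCCCCC(=O)Cl
Why: O-acylation with acid chloride and pyridine (Einhorn-type esterification) reaches the only free hydroxyl, whereas the indole N–H is not nucleophilic enough to be acylated without a strong base.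

Step 7
Reactants: 19 (2S)-3-methyl-2-[5-(3-methylbut-2-en-1-yl)-1H-indol-3-yl]-3-(triethylsilyloxy)butyl hexadecanoate
Product: 20 (2S)-3-hydroxy-3-methyl-2-[5-(3-methylbut-2-en-1-yl)-1H-indol-3-yl]butyl hexadecanoate
Conditions: HF·pyridine, pyridine, THF, 0 °C to rt
Reagents that add atoms: none
Why: Fluoride-driven desilylation (Si–F bond formation) in a pyridine-buffered medium frees the tertiary alcohol without ionising it, without cleaving or shifting the ester, and without affecting the prenyl alkene or the stereocentre.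

## Compound list
1 | 5-bromo-1H-indole | Brc1ccc2[nH]ccc2c1 | starting material
2 | tributyl(3-methylbut-2-en-1-yl)stannane | CCCC[Sn](CCCC)(CCCC)CC=C(C)C | starting material
3 | 5-(3-methylbut-2-en-1-yl)-1H-indole | CC(C)=CCc1ccc2[nH]ccc2c1 | intermediate
4 | (2R)-bornane-10,2-sultam, the (−)-camphorsultam (3aS,6R,7aR) | CC1(C)[C@@H]2CC[C@]13CS(=O)(=O)N[C@@H]3C2 | starting material
5 | acetyl chloride | CC(=O)Cl | starting material
6 | sodium salt of (2R)-bornane-10,2-sultam | CC1(C)[C@@H]2CC[C@]13CS(=O)(=O)[N-][C@@H]3C2.[Na+] | intermediate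
7 | (2R)-N-acetylbornane-10,2-sultam | CC1(C)[C@@H]2CC[C@]13CS(=O)(=O)N([C@@H]3C2)C(C)=O | intermediate
8 | acetone | CC(C)=O | starting material
9 | triethylsilyl trifluoromethanesulfonate | CC[Si](CC)(CC)OS(=O)(=O)C(F)(F)F | starting material
10 | lithium enolate of 7 | CC1(C)[C@@H]2CC[C@]13CS(=O)(=O)N([C@@H]3C2)C([O-])=C.[Li+] | intermediate
11 | lithium aldolate of 7 and acetone | CC1(C)[C@@H]2CC[C@]13CS(=O)(=O)N([C@@H]3C2)C(=O)CC(C)(C)[O-].[Li+] | intermediate
12 | (2R)-N-[3-methyl-3-(triethylsilyloxy)butanoyl]bornane-10,2-sultam | CC1(C)[C@@H]2CC[C@]13CS(=O)(=O)N([C@@H]3C2)C(=O)CC(C)(C)O[Si](CC)(CC)CC | intermediate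
13 | lithium (Z)-enolate of 12 | CC1(C)[C@@H]2CC[C@]13CS(=O)(=O)N([C@@H]3C2)/C([O-])=C/C(C)(C)O[Si](CC)(CC)CC.[Li+] | intermediate
14 | lithium 5-(3-methylbut-2-en-1-yl)indol-1-ide | CC(C)=CCc1ccc2[n-]ccc2c1.[Li+] | intermediate
15 | (2R)-N-{(2R)-3-methyl-2-[5-(3-methylbut-2-en-1-yl)-1H-indol-3-yl]-3-(triethylsilyloxy)butanoyl}bornane-10,2-sultam | CC1(C)[C@@H]2CC[C@]13CS(=O)(=O)N([C@@H]3C2)C(=O)[C@H](c4c[nH]c5ccc(CC=C(C)C)cc45)C(C)(C)O[Si](CC)(CC)CC | intermediate
16 | (2R)-3-methyl-2-[5-(3-methylbut-2-en-1-yl)-1H-indol-3-yl]-3-(triethylsilyloxy)butanal | O=C[C@H](c1c[nH]c2ccc(CC=C(C)C)cc12)C(C)(C)O[Si](CC)(CC)CC | intermediate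
17 | (2S)-3-methyl-2-[5-(3-methylbut-2-en-1-yl)-1H-indol-3-yl]-3-(triethylsilyloxy)butan-1-ol | OC[C@H](c1c[nH]c2ccc(CC=C(C)C)cc12)C(C)(C)O[Si](CC)(CC)CC | intermediate
18 | hexadecanoyl (palmitoyl) chloride | CCCCCCCCCCCCCCCC(=O)Cl | starting material
19 | (2S)-3-methyl-2-[5-(3-methylbut-2-en-1-yl)-1H-indol-3-yl]-3-(triethylsilyloxy)butyl hexadecanoate | CCCCCCCCCCCCCCCC(=O)OC[C@H](c1c[nH]c2ccc(CC=C(C)C)cc12)C(C)(C)O[Si](CC)(CC)CC | intermediate
20 | (2S)-3-hydroxy-3-methyl-2-[5-(3-methylbut-2-en-1-yl)-1H-indol-3-yl]butyl hexadecanoate (CNP0125367.1) | CCCCCCCCCCCCCCCC(=O)OC[C@H](c1c[nH]c2ccc(CC=C(C)C)cc12)C(C)(C)O | target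

## Step count
Total step count: 7.
Longest linear sequence: 6 (steps 2 to 7, from 4). Step 1 is the side branch.

## Three steps most likely to fail

**Step 4 (highest risk).**
- The reacting carbon is neopentyl-like.
- The enolate can lose triethylsilanolate.
- Indole homocoupling consumes oxidant.

The fallback sets out from 3 and comes back at 20. It replaces the oxidative coupling by an SN2 epoxide opening.
- 3 is N-silylated (NaH, TIPSCl, THF) to 5-(3-methylbut-2-en-1-yl)-1-(triisopropylsilyl)indole F1.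
- Bromination at C3 (NBS, THF, −78 °C) gives 3-bromo-5-(3-methylbut-2-en-1-yl)-1-(triisopropylsilyl)indole F2.
- t-BuLi (2 equiv, −78 °C) converts it to the 3-lithioindole F3.
- Separately, 3-methylbut-2-en-1-ol F4 is epoxidised under Sharpless conditions (Ti(OiPr)4, D-(−)-diisopropyl tartrate, TBHP, 4 Å sieves, −20 °C) to [(2R)-3,3-dimethyloxiran-2-yl]methanol F5.
- Silylation (TBSCl, imidazole) gives the epoxy TBS ether F6.
- F3 and F6 are combined with BF3·OEt2 at −78 °C. The aryllithium attacks the less substituted C2 with inversion and gives the (S)-configured bis-silyl tertiary alcohol F7.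
- TBAF removes both silyl groups to give (2S)-3-methyl-2-[5-(3-methylbut-2-en-1-yl)-1H-indol-3-yl]butane-1,3-diol F8.
- The primary hydroxyl of this diol is acylated selectively with 18 (1.0 equiv, pyridine, −20 °C) to give 20.

**Step 5.**
- The carbonyl is strongly shielded.
- The primary alkoxide formed could pull the TES group over from the tertiary oxygen by a 1,5 O-to-O shift.

The fallback sets out from 15 and comes back at 16, now isolated, and from there at 17.
- Commercial sodium ethanethiolate (THF, 0 °C) transfers the acyl group to sulfur. This gives S-ethyl (2R)-3-methyl-2-[5-(3-methylbut-2-en-1-yl)-1H-indol-3-yl]-3-(triethylsilyloxy)butanethioate F9 and recovered 4.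
- DIBAL-H (toluene, −78 °C) stops at aldehyde 16.
- NaBH4 in MeOH at −20 °C gives 17 through a weakly basic borate, which does not trigger silyl migration.

**Step 3.**
- The aldolate can undergo retro-aldol or β-lactonisation.
- Silylation of the hindered alkoxide may be incomplete.

The fallback sets out from 4 and comes back at 12. It takes the C–C bond from a purchased acid and replaces steps 2 and 3.
- 3-Hydroxy-3-methylbutanoic acid F10 is bis-silylated (TESCl, imidazole, DMF) to triethylsilyl 3-methyl-3-(triethylsilyloxy)butanoate F11.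
- Oxalyl chloride with catalytic DMF (CH2Cl2, 0 °C) turns the silyl ester directly into 3-methyl-3-(triethylsilyloxy)butanoyl chloride F12.
- This chloride acylates sodium sultamide 6 (from 4 and NaH, toluene, 0 °C) to give 12.

## Further compounds
F1 | step 4 | 5-(3-methylbut-2-en-1-yl)-1-(triisopropylsilyl)-1H-indole | c1cn([Si](C(C)C)(C(C)C)C(C)C)c2ccc(CC=C(C)C)cc12
F2 | step 4 | 3-bromo-5-(3-methylbut-2-en-1-yl)-1-(triisopropylsilyl)-1H-indole | Brc1cn([Si](C(C)C)(C(C)C)C(C)C)c2ccc(CC=C(C)C)cc12
F3 | step 4 | 3-lithio-5-(3-methylbut-2-en-1-yl)-1-(triisopropylsilyl)-1H-indole | [Li]c1cn([Si](C(C)C)(C(C)C)C(C)C)c2ccc(CC=C(C)C)cc12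
F4 | step 4 | 3-methylbut-2-en-1-ol | CC(C)=CCO
F5 | step 4 | [(2R)-3,3-dimethyloxiran-2-yl]methanol | CC1(C)O[C@@H]1CO
F6 | step 4 | tert-butyl{[(2R)-3,3-dimethyloxiran-2-yl]methoxy}dimethylsilane | CC1(C)O[C@@H]1CO[Si](C)(C)C(C)(C)C
F7 | step 4 | (3S)-4-(tert-butyldimethylsilyloxy)-2-methyl-3-[5-(3-methylbut-2-en-1-yl)-1-(triisopropylsilyl)-1H-indol-3-yl]butan-2-ol | CC(C)(C)[Si](C)(C)OC[C@H](c1cn([Si](C(C)C)(C(C)C)C(C)C)c2ccc(CC=C(C)C)cc12)C(C)(C)O
F8 | step 4 | (2S)-3-methyl-2-[5-(3-methylbut-2-en-1-yl)-1H-indol-3-yl]butane-1,3-diol | OC[C@H](c1c[nH]c2ccc(CC=C(C)C)cc12)C(C)(C)O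
F9 | step 5 | S-ethyl (2R)-3-methyl-2-[5-(3-methylbut-2-en-1-yl)-1H-indol-3-yl]-3-(triethylsilyloxy)butanethioate | CCSC(=O)[C@H](c1c[nH]c2ccc(CC=C(C)C)cc12)C(C)(C)O[Si](CC)(CC)CC
F10 | step 3 | 3-hydroxy-3-methylbutanoic acid | CC(C)(O)CC(=O)O
F11 | step 3 | triethylsilyl 3-methyl-3-(triethylsilyloxy)butanoate | CC[Si](CC)(CC)OC(=O)CC(C)(C)O[Si](CC)(CC)CC
F12 | step 3 | 3-methyl-3-(triethylsilyloxy)butanoyl chloride | CC[Si](CC)(CC)OC(C)(C)CC(=O)Cl
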